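The route rests on the C8–C9 bond of ring B (drimane numbering: C8 bears the C12 formyl group and the C7=C8 double bond, C9 the C11 formyl group). Because this bond is the centre of the 2-ene-1,4-dial, it is made sp2–sp2: a 6-exo Heck cyclization joins the α-bromoacrylate C7=C8(Br)–C12 to the methyl enol ether C9=C11–OMe of a ring A ketone. One operation closes ring B, installs the C7=C8 enoate and returns C11 as a dienol ether; the epimerizable C9–H is therefore created only in the last step, by protonation anti to the C10 methyl group.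

Key step: step 10

Remark 1: atoms are numbered as in drimanes (ring A: C1–C5 and C10; ring B: C5–C10; C11 on C9, C12 on C8); the catalyst of step 2 is assumed to give the 4R carbinol with the (R,R) ligand, the antipodal ligand being taken otherwise.
Remark 2: methyl bromo(triphenylphosphoranylidene)acetate is treated as a reagent, made in one operation from Ph3P=CHCO2Me (Br2, then NaOH).

Step 1
Reactants: 1 2,5-dimethylphenol
Product: 2 4,4-dimethoxy-2,5-dimethylcyclohexa-2,5-dien-1-one
Conditions: PhI(OAc)2 (2.2 equiv), MeOH, 0 °C to rt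
Reagents that add atoms: methanol, CO
Why: Oxidative dearomatization by the trivalent iodine reagent: para-methoxylation gives a 4-methoxyphenol that is oxidized a second time in methanol to the p-quinone monoketal, and no stereocenter is formed.

Step 2
Reactants: 2 4,4-dimethoxy-2,5-dimethylcyclohexa-2,5-dien-1-one
Product: 4 (4R)-4-hydroxy-2,4,5-trimethylcyclohexa-2,5-dien-1-one, via carbinol ketal 3 (not isolated)
Conditions: ZnMe2 (2.5 equiv), Ti(OiPr)4 (1.2 equiv), (R,R)-trans-1,2-bis(2-hydroxycamphor-10-sulfonamido)cyclohexane (5 mol%), toluene/hexane, rt; then 5% aq. oxalic acid, THF, 0 °C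
Reagents that add atoms: dimethylzinc, C[Zn]C; water, O
Why: Catalytic enantioselective 1,2-addition of a methyltitanium species (from ZnMe2 and Ti(OiPr)4) to the dienone carbonyl, in which the chiral titanium bis(sulfonamide) catalyst tells the α-methylated vinyl flank from the unsubstituted one and so sets the carbinol carbon (later C4) as R, followed by mild acid hydrolysis of the now doubly allylic ketal to the p-quinol.

Step 3
Reactants: 4 (4R)-4-hydroxy-2,4,5-trimethylcyclohexa-2,5-dien-1-one
Product: 6 (4R,5R,6S)-5-ethenyl-4-hydroxy-6-(hydroxymethyl)-3,4,6-trimethylcyclohex-2-en-1-one, via magnesium enolate 5 (not isolated)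
Conditions: CH2=CHMgBr (3.5 equiv), THF, −78 to −20 °C; then CH2O (gas), −78 to 0 °C; aq. NH4Cl
Reagents that add atoms: vinylmagnesium bromide, C=C[Mg]Br; formaldehyde, C=O
Why: Alkoxide-directed conjugate addition (the magnesium alkoxide delivers vinyl to the unsubstituted β-carbon on the oxygen-bearing face, setting C5 syn to the hydroxyl) followed by aldol trapping of the magnesium enolate with formaldehyde anti to the new vinyl group, which sets the C10 quaternary center with methyl cis to vinyl.

Step 4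
Reactants: 6 (4R,5R,6S)-5-ethenyl-4-hydroxy-6-(hydroxymethyl)-3,4,6-trimethylcyclohex-2-en-1-one
Product: 7 (5S,6S)-5-ethenyl-6-(hydroxymethyl)-3,4,6-trimethylcyclohex-3-en-1-one
Conditions: SmI2 (4 equiv), THF/MeOH, −78 °C; aq. NaHCO3
Reagents that add atoms: none
Why: Samarium diiodide reduction of a γ-hydroxy enone (vinylogous α-hydroxy ketone deoxygenation) should expel the C4 oxygen to give the dienolate, whose kinetic α-protonation by methanol leaves the tetrasubstituted C3=C4 alkene out of conjugation and erases the C4 stereocenter after it has relayed its chirality to C5 and C10.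

Step 5
Reactants: 7 (5S,6S)-5-ethenyl-6-(hydroxymethyl)-3,4,6-trimethylcyclohex-3-en-1-one
Product: 8 (1S,2S)-2-ethenyl-1,3,4-trimethyl-6-oxocyclohex-3-ene-1-carbaldehyde
Conditions: Dess–Martin periodinane, NaHCO3, CH2Cl2, 0 °C
Reagents that add atoms: none
Why: Dess–Martin oxidation under buffered, non-basic conditions should convert the neopentyl primary alcohol into the non-enolizable β-keto aldehyde without conjugating the β,γ-unsaturated ketone.

Step 6
Reactants: 8 (1S,2S)-2-ethenyl-1,3,4-trimethyl-6-oxocyclohex-3-ene-1-carbaldehyde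
Product: 9 (5S,6S)-5-ethenyl-6-(2-methoxyethenyl)-3,4,6-trimethylcyclohex-3-en-1-one (E/Z mixture)
Conditions: MeOCH2PPh3Cl, KN(SiMe3)2, THF, −78 to 0 °C
Reagents that add atoms: (methoxymethyl)triphenylphosphonium chloride, COC[P+](c1ccccc1)(c1ccccc1)c1ccccc1.[Cl-]
Why: Wittig olefination: the unstabilized methoxymethylene ylide should add to the aldehyde much faster than to the hindered α-quaternary ketone, and the E/Z mixture of the enol ether is of no consequence.

Step 7
Reactants: 9 (5S,6S)-5-ethenyl-6-(2-methoxyethenyl)-3,4,6-trimethylcyclohex-3-en-1-one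
Product: 11 (5S,6S)-5-(2-hydroxyethyl)-6-(2-methoxyethenyl)-3,4,6-trimethylcyclohex-3-en-1-one, via catechol boronate 10 (not isolated)
Conditions: catecholborane (1.5 equiv), RhCl(PPh3)3 (3 mol%), THF, 0 °C to rt; then H2O2, pH 7 phosphate buffer, 0 °C
Reagents that add atoms: hydrogen peroxide, OO
Why: Rhodium-catalysed hydroboration with catecholborane should be anti-Markovnikov and selective for the monosubstituted vinyl group over the ketone, the 1,2-disubstituted enol ether and the tetrasubstituted alkene, and buffered peroxide oxidation then gives the primary alcohol.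

Step 8
Reactants: 11 (5S,6S)-5-(2-hydroxyethyl)-6-(2-methoxyethenyl)-3,4,6-trimethylcyclohex-3-en-1-one
Product: 12 2-[(1S,6S)-6-(2-methoxyethenyl)-2,3,6-trimethyl-5-oxocyclohex-2-en-1-yl]acetaldehyde
Conditions: Dess–Martin periodinane, NaHCO3, CH2Cl2, 0 °C
Reagents that add atoms: none
Why: Dess–Martin oxidation, again buffered, should give the aldehyde without touching the enol ether or the β,γ-unsaturated ketone.

Step 9
Reactants: 12 2-[(1S,6S)-6-(2-methoxyethenyl)-2,3,6-trimethyl-5-oxocyclohex-2-en-1-yl]acetaldehyde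
Product: 13 methyl (2Z)-2-bromo-4-[(1S,6S)-6-(2-methoxyethenyl)-2,3,6-trimethyl-5-oxocyclohex-2-en-1-yl]but-2-enoate
Conditions: Ph3P=C(Br)CO2Me (1.2 equiv), CH2Cl2, rt
Reagents that add atoms: methyl bromo(triphenylphosphoranylidene)acetate, COC(=O)C(Br)=P(c1ccccc1)(c1ccccc1)c1ccccc1
Why: Wittig olefination with a stabilized α-bromo ylide should react only at the aldehyde and give the Z bromoacrylate (ester trans to the chain), the geometry that places bromine cis to C6.

Step 10
Reactants: 13 methyl (2Z)-2-bromo-4-[(1S,6S)-6-(2-methoxyethenyl)-2,3,6-trimethyl-5-oxocyclohex-2-en-1-yl]but-2-enoate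
Product: 14 methyl (4aS,8aS)-1-(methoxymethylidene)-5,6,8a-trimethyl-8-oxo-1,4,4a,7,8,8a-hexahydronaphthalene-2-carboxylate (E/Z mixture at C9=C11)
Conditions: Pd(OAc)2 (10 mol%), PPh3 (25 mol%), KOAc (3 equiv), DMF, 75 °C
Reagents that add atoms: none
Why: Oxidative addition of zerovalent palladium into the C8–Br bond, syn carbopalladation of the enol ether with C8 bonding to C9, and β-hydride elimination of the C9 hydrogen should regenerate a C9=C11 enol ether, now conjugated with the new C7=C8 enoate. The closest known reaction type is the intramolecular Heck cyclization of a vinyl halide onto an alkyl enol ether. Ring B is closed in the 6-exo-trig mode. No stereocenter is created: C9 becomes sp2, so both enol ether isomers of 13 converge on 14 and the C9 configuration is left to the final protonation, while C5 and C10 are untouched. The step needs bond formation at C9 and not at C11 (7-endo) or at C4 of the ring alkene (5-exo); the neutral, halide-bound palladium pathway favours attack β to oxygen in the smaller ring, the tetrasubstituted C3=C4 alkene is a poor partner for insertion, and the Z geometry of the bromoacrylate holds palladium cis to the tether. KOAc is too weak a base to conjugate the β,γ-unsaturated ketone.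

Step 11
Reactants: 14 methyl (4aS,8aS)-1-(methoxymethylidene)-5,6,8a-trimethyl-8-oxo-1,4,4a,7,8,8a-hexahydronaphthalene-2-carboxylate
Product: 15 [(4aS,8R,8aS)-8-hydroxy-1-(methoxymethylidene)-5,6,8a-trimethyl-1,4,4a,7,8,8a-hexahydronaphthalen-2-yl]methanol
Conditions: LiAlH4, Et2O, −78 to 0 °C; then H2O, aq. NaOH
Reagents that add atoms: none
Why: Hydride reduction: LiAlH4 should reduce the enoate 1,2 to the allylic alcohol and the C1 ketone by axial attack on the α face, anti to the axial C10 methyl and away from the peri C11 group, which sets C1 as the equatorial 1β-alcohol (R).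

Step 12
Reactants: 15 [(4aS,8R,8aS)-8-hydroxy-1-(methoxymethylidene)-5,6,8a-trimethyl-1,4,4a,7,8,8a-hexahydronaphthalen-2-yl]methanol
Product: 16 (4aS,8R,8aS)-8-hydroxy-1-(methoxymethylidene)-5,6,8a-trimethyl-1,4,4a,7,8,8a-hexahydronaphthalene-2-carbaldehyde
Conditions: MnO2 (excess), CH2Cl2, rt
Reagents that add atoms: none
Why: Allylic oxidation with MnO2 should oxidize only the primary allylic alcohol to the enal under neutral conditions, leaving the homoallylic secondary alcohol and the acid-sensitive dienol ether untouched.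

Step 13
Reactants: 16 (4aS,8R,8aS)-8-hydroxy-1-(methoxymethylidene)-5,6,8a-trimethyl-1,4,4a,7,8,8a-hexahydronaphthalene-2-carbaldehyde; 17 3-phenylprop-2-ynoic acid
Product: 18 (1R,4aS,8aS)-7-formyl-8-(methoxymethylidene)-3,4,8a-trimethyl-1,2,4a,5,8,8a-hexahydronaphthalen-1-yl 3-phenylprop-2-ynoate
Conditions: N,N'-dicyclohexylcarbodiimide, DMAP (0.3 equiv), CH2Cl2, 0 °C to rt
Reagents that add atoms: none
Why: Steglich esterification (carbodiimide activation with DMAP acyl transfer) should acylate the hindered secondary alcohol with the slim, linear alkynoic acid, the amine buffering the dienol ether against the acid.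

Step 14
Reactants: 18 (1R,4aS,8aS)-7-formyl-8-(methoxymethylidene)-3,4,8a-trimethyl-1,2,4a,5,8,8a-hexahydronaphthalen-1-yl 3-phenylprop-2-ynoate
Product: 19 (1R,4aS,8aS)-7-formyl-8-(methoxymethylidene)-3,4,8a-trimethyl-1,2,4a,5,8,8a-hexahydronaphthalen-1-yl (2Z)-3-phenylprop-2-enoate
Conditions: H2 (1 atm), Lindlar catalyst (Pd on CaCO3, poisoned with Pb(OAc)2), quinoline, EtOAc, rt
Reagents that add atoms: none
Why: Lindlar semihydrogenation should add one equivalent of hydrogen syn to the alkyne to give the Z cinnamate, while the trisubstituted enal, the dienol ether and the tetrasubstituted alkene are not reduced on the poisoned catalyst.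

Step 15
Reactants: 19 (1R,4aS,8aS)-7-formyl-8-(methoxymethylidene)-3,4,8a-trimethyl-1,2,4a,5,8,8a-hexahydronaphthalen-1-yl (2Z)-3-phenylprop-2-enoate
Product: 20 (1R,4aS,8R,8aS)-7,8-diformyl-3,4,8a-trimethyl-1,2,4a,5,8,8a-hexahydronaphthalen-1-yl (2Z)-3-phenylprop-2-enoate
Conditions: 0.1 M aq. oxalic acid, THF, 0 °C
Reagents that add atoms: water, O
Why: Acid-catalysed enol ether hydrolysis: kinetic protonation at C9 (not at C7, whose cation would sit next to the formyl-bearing C8) should occur on the α face anti to the axial C10 methyl, setting C9 as R with the formyl group β, and the oxocarbenium ion is hydrolysed to the C11 aldehyde without the base that would epimerize C9.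

Compound list
1 | 2,5-dimethylphenol | Cc1ccc(C)c(O)c1 | starting material
2 | 4,4-dimethoxy-2,5-dimethylcyclohexa-2,5-dien-1-one | COC1(OC)C=C(C)C(=O)C=C1C | intermediate
3 | (1R)-4,4-dimethoxy-1,2,5-trimethylcyclohexa-2,5-dien-1-ol (formed as its metal alkoxide) | C[C@@]1(O)C=C(C)C(OC)(OC)C=C1C | intermediate
4 | (4R)-4-hydroxy-2,4,5-trimethylcyclohexa-2,5-dien-1-one | C[C@@]1(O)C=C(C)C(=O)C=C1C | intermediate
5 | bis(bromomagnesium) salt (C1 enolate and C4 alkoxide) of (4R,5R)-5-ethenyl-4-hydroxy-3,4,6-trimethylcyclohex-2-en-1-one, vinyl cis to the C4 oxygen | C=C[C@@H]1C(C)=C(O[Mg]Br)C=C(C)[C@]1(C)O[Mg]Br | intermediate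
6 | (4R,5R,6S)-5-ethenyl-4-hydroxy-6-(hydroxymethyl)-3,4,6-trimethylcyclohex-2-en-1-one | OC[C@@]1(C)C(=O)C=C(C)[C@](C)(O)[C@@H]1C=C | intermediate
7 | (5S,6S)-5-ethenyl-6-(hydroxymethyl)-3,4,6-trimethylcyclohex-3-en-1-one | OC[C@@]1(C)C(=O)CC(C)=C(C)[C@@H]1C=C | intermediate
8 | (1S,2S)-2-ethenyl-1,3,4-trimethyl-6-oxocyclohex-3-ene-1-carbaldehyde | O=C[C@@]1(C)C(=O)CC(C)=C(C)[C@@H]1C=C | intermediate
9 | (5S,6S)-5-ethenyl-6-(2-methoxyethenyl)-3,4,6-trimethylcyclohex-3-en-1-one, E/Z mixture | COC=C[C@@]1(C)C(=O)CC(C)=C(C)[C@@H]1C=C | intermediate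
10 | 2-{2-[(1S,6S)-6-(2-methoxyethenyl)-2,3,6-trimethyl-5-oxocyclohex-2-en-1-yl]ethyl}-1,3,2-benzodioxaborole | COC=C[C@@]1(C)C(=O)CC(C)=C(C)[C@@H]1CCB1Oc2ccccc2O1 | intermediate
11 | (5S,6S)-5-(2-hydroxyethyl)-6-(2-methoxyethenyl)-3,4,6-trimethylcyclohex-3-en-1-one | COC=C[C@@]1(C)C(=O)CC(C)=C(C)[C@@H]1CCO | intermediate
12 | 2-[(1S,6S)-6-(2-methoxyethenyl)-2,3,6-trimethyl-5-oxocyclohex-2-en-1-yl]acetaldehyde | COC=C[C@@]1(C)C(=O)CC(C)=C(C)[C@@H]1CC=O | intermediate
13 | methyl (2Z)-2-bromo-4-[(1S,6S)-6-(2-methoxyethenyl)-2,3,6-trimethyl-5-oxocyclohex-2-en-1-yl]but-2-enoate | COC=C[C@@]1(C)C(=O)CC(C)=C(C)[C@@H]1C/C=C(\Br)C(=O)OC | intermediate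
14 | methyl (4aS,8aS)-1-(methoxymethylidene)-5,6,8a-trimethyl-8-oxo-1,4,4a,7,8,8a-hexahydronaphthalene-2-carboxylate, E/Z mixture | CC1=C(C)[C@@H]2CC=C(C(=O)OC)C(=COC)[C@@]2(C)C(=O)C1 | intermediate
15 | [(4aS,8R,8aS)-8-hydroxy-1-(methoxymethylidene)-5,6,8a-trimethyl-1,4,4a,7,8,8a-hexahydronaphthalen-2-yl]methanol | CC1=C(C)[C@@H]2CC=C(CO)C(=COC)[C@@]2(C)[C@H](O)C1 | intermediate
16 | (4aS,8R,8aS)-8-hydroxy-1-(methoxymethylidene)-5,6,8a-trimethyl-1,4,4a,7,8,8a-hexahydronaphthalene-2-carbaldehyde | CC1=C(C)[C@@H]2CC=C(C=O)C(=COC)[C@@]2(C)[C@H](O)C1 | intermediate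
17 | 3-phenylprop-2-ynoic acid | OC(=O)C#Cc1ccccc1 | starting material
18 | (1R,4aS,8aS)-7-formyl-8-(methoxymethylidene)-3,4,8a-trimethyl-1,2,4a,5,8,8a-hexahydronaphthalen-1-yl 3-phenylprop-2-ynoate | CC1=C(C)[C@@H]2CC=C(C=O)C(=COC)[C@@]2(C)[C@H](OC(=O)C#Cc2ccccc2)C1 | intermediate
19 | (1R,4aS,8aS)-7-formyl-8-(methoxymethylidene)-3,4,8a-trimethyl-1,2,4a,5,8,8a-hexahydronaphthalen-1-yl (2Z)-3-phenylprop-2-enoate | CC1=C(C)[C@@H]2CC=C(C=O)C(=COC)[C@@]2(C)[C@H](OC(=O)/C=C\c2ccccc2)C1 | intermediate
20 | (1R,4aS,8R,8aS)-7,8-diformyl-3,4,8a-trimethyl-1,2,4a,5,8,8a-hexahydronaphthalen-1-yl (2Z)-3-phenylprop-2-enoate | CC1=C(C)[C@@H]2CC=C(C=O)[C@H](C=O)[C@@]2(C)[C@H](OC(=O)/C=C\c2ccccc2)C1 | target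

Total step count: 15. Longest linear sequence: 15 steps (1 to 20).

Steps most likely to fail

Step 10 (key step). The carbopalladation may not discriminate as needed: insertion at C11 (7-endo) or into the ring alkene (5-exo) could compete, or the hindered enol ether could react so slowly that the vinylpalladium species decomposes. The fallback makes C9 the nucleophile instead of an olefin acceptor. It sets out from 13: hydrolysis of the enol ether (aq. oxalic acid, THF) should give the homologated aldehyde methyl (2Z)-2-bromo-4-[2,3,6-trimethyl-5-oxo-6-(2-oxoethyl)cyclohex-2-en-1-yl]but-2-enoate F1. A palladium-catalysed intramolecular α-alkenylation of the aldehyde enolate (Pd(OAc)2, rac-BINAP, Cs2CO3, dioxane, 80 °C) then forms the same C8–C9 bond, with the regiochemistry fixed by the enolate carbon, to give methyl 1-formyl-5,6,8a-trimethyl-8-oxo-1,4,4a,7,8,8a-hexahydronaphthalene-2-carboxylate F2. Deprotonation of its most acidic C9–H (KN(SiMe3)2, THF/HMPA, −78 °C) and O-methylation of the extended enolate with MeOTf should come back to the route at 14.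

Step 2. Enantioface discrimination may be too low, because the two flanks of the carbonyl differ by a single methyl group, and the 1,2-addition may be slow. The fallback sets the absolute configuration at C5 by a catalyst-controlled conjugate addition and introduces the C4 methyl later. It sets out from 2 and comes back at 7:
- Rhodium-catalysed asymmetric conjugate vinylation (CH2=CHBF3K, [Rh(cod)2]BF4/(S)-BINAP, toluene/H2O, 80 °C) should give 5-ethenyl-4,4-dimethoxy-3,6-dimethylcyclohex-2-en-1-one F3.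
- α'-Alkylation anti to the vinyl group (LiN(iPr)2, THF, −78 °C; iPr3SiOCH2Cl) gives 5-ethenyl-4,4-dimethoxy-3,6-dimethyl-6-{[tri(propan-2-yl)silyl]oxymethyl}cyclohex-2-en-1-one F4.
- Ketal hydrolysis (aq. oxalic acid, THF) gives 6-ethenyl-2,5-dimethyl-5-{[tri(propan-2-yl)silyl]oxymethyl}cyclohex-2-ene-1,4-dione F5, which is used at once because C5 is then epimerizable.
- MeMgBr/CeCl3 (THF, −78 °C) adds to the less hindered C4 carbonyl to give 5-ethenyl-4-hydroxy-3,4,6-trimethyl-6-{[tri(propan-2-yl)silyl]oxymethyl}cyclohex-2-en-1-one F6; both C4 epimers serve.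
- SmI2 (THF/MeOH, −78 °C) gives 5-ethenyl-3,4,6-trimethyl-6-{[tri(propan-2-yl)silyl]oxymethyl}cyclohex-3-en-1-one F7, and Bu4NF (THF) removes the silyl group to reach 7.

Step 3. The Grignard reagent may add 1,2 to the dienone carbonyl or transfer incompletely to the α-methylated arm, and the one-pot aldol may be capricious. The fallback is catalyst-controlled and stepwise. It sets out from 4: rhodium-catalysed conjugate vinylation with the BINAP antipode matched to the substrate (CH2=CHBF3K, [Rh(cod)2]BF4/BINAP, dioxane/H2O, 60 °C) should give 5-ethenyl-4-hydroxy-3,4,6-trimethylcyclohex-2-en-1-one F8. LiN(iPr)2 (2.2 equiv, THF, −78 °C; alkoxide and α'-enolate) followed by CH2O then hydroxymethylates anti to the vinyl group and comes back to the route at 6.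

Further compounds
F1 | step 10 | methyl (2Z)-2-bromo-4-[2,3,6-trimethyl-5-oxo-6-(2-oxoethyl)cyclohex-2-en-1-yl]but-2-enoate (ring stereocenters as in 13) | O=CC[C@@]1(C)C(=O)CC(C)=C(C)[C@@H]1C/C=C(\Br)C(=O)OC
F2 | step 10 | methyl (4aS,8aS)-1-formyl-5,6,8a-trimethyl-8-oxo-1,4,4a,7,8,8a-hexahydronaphthalene-2-carboxylate (C1 epimers) | CC1=C(C)[C@@H]2CC=C(C(=O)OC)C(C=O)[C@@]2(C)C(=O)C1
F3 | step 2 | 5-ethenyl-4,4-dimethoxy-3,6-dimethylcyclohex-2-en-1-one (C5 as in 7, C6 epimers) | C=C[C@@H]1C(C)C(=O)C=C(C)C1(OC)OC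
F4 | step 2 | 5-ethenyl-4,4-dimethoxy-3,6-dimethyl-6-{[tri(propan-2-yl)silyl]oxymethyl}cyclohex-2-en-1-one (methyl cis to vinyl) | C=C[C@@H]1[C@@](C)(CO[Si](C(C)C)(C(C)C)C(C)C)C(=O)C=C(C)C1(OC)OC
F5 | step 2 | 6-ethenyl-2,5-dimethyl-5-{[tri(propan-2-yl)silyl]oxymethyl}cyclohex-2-ene-1,4-dione (methyl cis to vinyl) | C=C[C@@H]1[C@@](C)(CO[Si](C(C)C)(C(C)C)C(C)C)C(=O)C=C(C)C1=O
F6 | step 2 | 5-ethenyl-4-hydroxy-3,4,6-trimethyl-6-{[tri(propan-2-yl)silyl]oxymethyl}cyclohex-2-en-1-one (C4 epimers) | C=C[C@@H]1[C@@](C)(CO[Si](C(C)C)(C(C)C)C(C)C)C(=O)C=C(C)C1(C)O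
F7 | step 2 | 5-ethenyl-3,4,6-trimethyl-6-{[tri(propan-2-yl)silyl]oxymethyl}cyclohex-3-en-1-one (stereocenters as in 7) | C=C[C@@H]1[C@@](C)(CO[Si](C(C)C)(C(C)C)C(C)C)C(=O)CC(C)=C1C
F8 | step 3 | (4R,5R)-5-ethenyl-4-hydroxy-3,4,6-trimethylcyclohex-2-en-1-one (C6 epimers) | C=C[C@@H]1C(C)C(=O)C=C(C)[C@]1(C)O
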